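**Retrosynthetic overview**
- The side chain is cut at C2'–C3'. An sp3–sp2 Negishi coupling joins a silyl-protected (S)-2-(2-iodoethyl)-2-methyl-2H-chromene to an E-alkenyl iodide made from dihydro-β-ionone (terminal alkyne, then zirconium-catalysed methylalumination and iodination). The phenol is freed last.
- The C3=C4 bond is traced back to a benzylic C4 alcohol and the iodide to a primary alcohol. Both hydroxyls come from reduction of a bridged chroman lactol.
- The plan rests on one feature: C2, its methyl group, C3, C1' and C2' are a hidden prenal (β-carbon = C2; γ-methyls = C3 and the C2 methyl; α-carbon and formyl carbon = C1' and C2'). The lactol is therefore cut at C3–C4, O1–C2 and the hemiacetal C–O bond into prenal and a 5-silyloxysalicylaldehyde, which one amine-catalysed domino reaction joins while setting the quaternary C2.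
- Ring order: the benzene and cyclohexene rings are bought. The pyran ring and a temporary lactol ring close together in the key step, and the lactol ring is reopened by reduction.

Key step: step 2

Atom labels: chromene numbering O1, C2, C3, C4; C1' and C2' are the first two side-chain carbons on C2.
Assumption: the sense of induction is assigned from published examples of this domino reaction. Should the lactol prove to be the antipode, the (S)-catalyst is used with no other change.

**Step 1**
Reactants: 1 2,5-dihydroxybenzaldehyde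
Product: 2 5-[(tert-butyldimethylsilyl)oxy]-2-hydroxybenzaldehyde
Conditions: TBSCl (1.05 equiv), imidazole, CH2Cl2, 0 °C
Reagents that add atoms: tert-butyldimethylsilyl chloride, CC(C)(C)[Si](C)(C)Cl
Why: Base-mediated O-silylation should be selective for the 5-hydroxyl because the 2-hydroxyl is held in a hydrogen bond to the formyl group and is more hindered; no stereocentre is involved.

**Step 2**
Reactants: 2 5-[(tert-butyldimethylsilyl)oxy]-2-hydroxybenzaldehyde; 3 prenal (3-methylbut-2-enal)
Product: 6 (2R,6R)-8-[(tert-butyldimethylsilyl)oxy]-2-methyl-3,4-dihydro-2H,6H-2,6-methano-1,5-benzodioxocin-4-ol (bridged chroman lactol; both anomers), via aldol enal 4 (not isolated), via chroman hydroxy aldehyde 5 (not isolated)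
Conditions: (R)-2-{bis[3,5-bis(trifluoromethyl)phenyl][(trimethylsilyl)oxy]methyl}pyrrolidine (30 mol %), PhCO2H (30 mol %), toluene, rt; 3 (3 equiv) added slowly
Reagents that add atoms: none
Why: The amine condenses with 3 to an iminium ion that loses a γ-proton to the cross-conjugated dienamine, whose terminal CH2 adds to the formyl carbon of 2 (C3–C4 bond) and regenerates an α,β-unsaturated iminium ion (4 in its iminium form); this is the known diarylprolinol silyl ether catalysed domino vinylogous aldol/oxa-Michael reaction of salicylaldehydes with β-methyl enals. The pyran ring closes by 6-exo-trig oxa-Michael addition of the phenol oxygen to the β-carbon (O1–C2), and after hydrolysis to 5 the lactol ring closes by 6-exo-trig addition of the C4 hydroxyl to the formyl carbon. C2 is set in the oxa-Michael step: by analogy with published examples, the (R)-catalyst should place the catalyst-bound two-carbon arm and the methyl group as drawn. C4 is tied to C2 because only the isomer with the C4 oxygen and the C2 acetaldehyde arm cis (both axial) can bridge, and since the aldol and oxa-Michael steps are reversible, mismatched material should be returned and drained into the one bridged lactol, whose hemiacetal carbon is left to equilibrate. The step needs γ- instead of α-attack of the dienamine and aldol addition before oxa-Michael addition (the reverse order would end in a 2,2-dimethylchromene-3-carbaldehyde): the β,β-disubstitution of 3 hinders direct conjugate addition of the phenol and leaves the exocyclic CH2 as the accessible nucleophilic terminus, the ortho hydroxyl activates the formyl group of 2 by hydrogen bonding, and the lactol trap removes the product from all equilibria. Self-condensation of 3 is held down by adding it slowly and in excess.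

**Step 3**
Reactants: 6 bridged chroman lactol
Product: 7 (2S,4R)-6-[(tert-butyldimethylsilyl)oxy]-2-(2-hydroxyethyl)-2-methylchroman-4-ol
Conditions: NaBH4, EtOH–THF, 0 °C
Reagents that add atoms: none
Why: In this borohydride reduction of a lactol, the hemiacetal of 6 stands in ring–chain equilibrium with the hydroxy aldehyde 5 of step 2, whose formyl group should take up hydride irreversibly and faster than any retro-oxa-Michael opening, so C2 and C4 are kept and the aryl silyl ether survives at 0 °C.

**Step 4**
Reactants: 7 (2S,4R)-diol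
Product: 8 (2R,4R)-6-[(tert-butyldimethylsilyl)oxy]-2-(2-iodoethyl)-2-methylchroman-4-ol
Conditions: I2 (1.1 equiv), PPh3 (1.1 equiv), imidazole, CH2Cl2, 0 °C
Reagents that add atoms: iodine, II
Why: In this Appel-type iodination the unhindered primary hydroxyl should form the alkoxyphosphonium ion and be displaced by iodide (SN2) much faster than the hindered secondary benzylic hydroxyl reacts, and neither stereocentre is touched (the descriptor at C2 changes only because of the priority of iodine).

**Step 5**
Reactants: 8 (2R,4R)-iodo alcohol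
Product: 9 tert-butyl{[(2S)-2-(2-iodoethyl)-2-methyl-2H-chromen-6-yl]oxy}dimethylsilane
Conditions: Burgess reagent (methyl N-(triethylammoniosulfonyl)carbamate, 1.5 equiv), benzene, 50 °C
Reagents that add atoms: none
Why: Burgess dehydration of the benzylic sulfamate ester by syn elimination with a C3 hydrogen (the only β-hydrogens present) should give the aryl-conjugated C3=C4 bond under neutral conditions, which removes the C4 stereocentre and leaves C2, the iodide and the silyl ether intact.

**Step 6**
Reactants: 10 dihydro-β-ionone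
Product: 12 2-(but-3-yn-1-yl)-1,3,3-trimethylcyclohex-1-ene, via enol phosphate 11 (not isolated)
Conditions: LiN(i-Pr)2 (1.1 equiv), THF, −78 °C; ClP(O)(OEt)2, −78 °C to rt; then LiN(i-Pr)2 (2.3 equiv), −78 °C to rt; aq. NH4Cl
Reagents that add atoms: none
Why: Kinetic deprotonation at the methyl group, O-phosphorylation of the terminal enolate and amide-induced β-elimination of diethyl phosphate (methyl ketone to terminal alkyne by enol phosphate elimination) should give the alkyne, held as its acetylide until work-up.

**Step 7**
Reactants: 12 2-(but-3-yn-1-yl)-1,3,3-trimethylcyclohex-1-ene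
Product: 14 2-[(3E)-4-iodo-3-methylbut-3-en-1-yl]-1,3,3-trimethylcyclohex-1-ene, via alkenylalane 13 (not isolated)
Conditions: AlMe3 (2.5 equiv), Cp2ZrCl2 (0.25 equiv), CH2Cl2, 0 °C to rt; then I2, THF, −30 to 0 °C
Reagents that add atoms: trimethylaluminium, C[Al](C)C; iodine, II
Why: Zirconium-catalysed carboalumination (Negishi) adds methyl and aluminium syn across the terminal alkyne with aluminium on the terminal carbon, and iodinolysis with retention should give the E-alkenyl iodide, the tetrasubstituted ring alkene being inert.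

**Step 8**
Reactants: 9 (S)-chromenylethyl iodide; 14 E-alkenyl iodide
Product: 16 tert-butyldimethyl({(2S)-2-methyl-2-[(3E)-4-methyl-6-(2,6,6-trimethylcyclohex-1-en-1-yl)hex-3-en-1-yl]-2H-chromen-6-yl}oxy)silane, via alkylzinc iodide 15 (not isolated)
Conditions: 9, Zn dust (activated with BrCH2CH2Br and Me3SiCl), LiCl, THF, 40 °C; then 14, Pd(PPh3)4 (5 mol %), THF, rt to 45 °C
Reagents that add atoms: none
Why: In this Negishi coupling, LiCl-assisted zinc insertion into the primary C–I bond should give an alkylzinc iodide that tolerates the silyl ether and the chromene, and zerovalent palladium joins it to the alkenyl iodide by oxidative addition, transmetalation and reductive elimination with retention of the E geometry, C2 not being involved.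

**Step 9**
Reactants: 16 silyl ether of the target
Product: 17 (2S)-2-methyl-2-[(3E)-4-methyl-6-(2,6,6-trimethylcyclohex-1-en-1-yl)hex-3-en-1-yl]-2H-chromen-6-ol
Conditions: Bu4NF (1.1 equiv), AcOH (1.1 equiv), THF, 0 °C, argon
Reagents that add atoms: none
Why: Fluoride-induced cleavage of the aryl silyl ether, buffered with acetic acid, should free the phenol without touching the chromene, the alkenes or C2.

**Compound list**
1 | 2,5-dihydroxybenzaldehyde | O=Cc1cc(O)ccc1O | starting material
2 | 5-[(tert-butyldimethylsilyl)oxy]-2-hydroxybenzaldehyde | O=Cc1cc(O[Si](C)(C)C(C)(C)C)ccc1O | intermediate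
3 | prenal (3-methylbut-2-enal) | CC(C)=CC=O | starting material
4 | (2E,5R)-5-{5-[(tert-butyldimethylsilyl)oxy]-2-hydroxyphenyl}-5-hydroxy-3-methylpent-2-enal (γ-aldol adduct, carried in the flask as its iminium ion with the catalyst) | C/C(=C\C=O)C[C@@H](O)c1cc(O[Si](C)(C)C(C)(C)C)ccc1O | intermediate
5 | 2-{(2R,4R)-6-[(tert-butyldimethylsilyl)oxy]-4-hydroxy-2-methylchroman-2-yl}acetaldehyde | C[C@]1(CC=O)C[C@@H](O)c2cc(O[Si](C)(C)C(C)(C)C)ccc2O1 | intermediate
6 | (2R,6R)-8-[(tert-butyldimethylsilyl)oxy]-2-methyl-3,4-dihydro-2H,6H-2,6-methano-1,5-benzodioxocin-4-ol (chroman whose C4 oxygen and C2 CH2 arm are joined through a hemiacetal carbon; both anomers) | C[C@@]12C[C@@H](OC(O)C1)c1cc(O[Si](C)(C)C(C)(C)C)ccc1O2 | intermediate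
7 | (2S,4R)-6-[(tert-butyldimethylsilyl)oxy]-2-(2-hydroxyethyl)-2-methylchroman-4-ol | C[C@]1(CCO)C[C@@H](O)c2cc(O[Si](C)(C)C(C)(C)C)ccc2O1 | intermediate
8 | (2R,4R)-6-[(tert-butyldimethylsilyl)oxy]-2-(2-iodoethyl)-2-methylchroman-4-ol | C[C@]1(CCI)C[C@@H](O)c2cc(O[Si](C)(C)C(C)(C)C)ccc2O1 | intermediate
9 | tert-butyl{[(2S)-2-(2-iodoethyl)-2-methyl-2H-chromen-6-yl]oxy}dimethylsilane | C[C@]1(CCI)C=Cc2cc(O[Si](C)(C)C(C)(C)C)ccc2O1 | intermediate
10 | dihydro-β-ionone, 4-(2,6,6-trimethylcyclohex-1-en-1-yl)butan-2-one | CC(=O)CCC1=C(C)CCCC1(C)C | starting material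
11 | diethyl 4-(2,6,6-trimethylcyclohex-1-en-1-yl)but-1-en-2-yl phosphate | C=C(OP(=O)(OCC)OCC)CCC1=C(C)CCCC1(C)C | intermediate
12 | 2-(but-3-yn-1-yl)-1,3,3-trimethylcyclohex-1-ene | C#CCCC1=C(C)CCCC1(C)C | intermediate
13 | dimethyl[(1E)-2-methyl-4-(2,6,6-trimethylcyclohex-1-en-1-yl)but-1-en-1-yl]alane | C/C(=C\[Al](C)C)CCC1=C(C)CCCC1(C)C | intermediate
14 | 2-[(3E)-4-iodo-3-methylbut-3-en-1-yl]-1,3,3-trimethylcyclohex-1-ene | C/C(=C\I)CCC1=C(C)CCCC1(C)C | intermediate
15 | {2-[(2S)-6-[(tert-butyldimethylsilyl)oxy]-2-methyl-2H-chromen-2-yl]ethyl}zinc iodide | C[C@]1(CC[Zn]I)C=Cc2cc(O[Si](C)(C)C(C)(C)C)ccc2O1 | intermediate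
16 | tert-butyldimethyl({(2S)-2-methyl-2-[(3E)-4-methyl-6-(2,6,6-trimethylcyclohex-1-en-1-yl)hex-3-en-1-yl]-2H-chromen-6-yl}oxy)silane | CC1=C(CC/C(C)=C/CC[C@@]2(C)C=Cc3cc(O[Si](C)(C)C(C)(C)C)ccc3O2)C(C)(C)CCC1 | intermediate
17 | (2S)-2-methyl-2-[(3E)-4-methyl-6-(2,6,6-trimethylcyclohex-1-en-1-yl)hex-3-en-1-yl]-2H-chromen-6-ol | CC1=C(CC/C(C)=C/CC[C@@]2(C)C=Cc3cc(O)ccc3O2)C(C)(C)CCC1 | target

**Step count and risks**
Total: 9 steps. Longest linear sequence: 7 steps (steps 1, 2, 3, 4, 5, 8, 9); the side-chain branch is steps 6 and 7.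

Steps most likely to fail:

1. Step 2. The phenol may add to catalyst-free enal, so that both faces of C2 are used and the lactol forms in low enantiomeric purity; self-condensation of prenal would only lower the yield. The fallback sets out from diol 7 of insufficient enantiomeric purity and comes back at 7. Because the lactol bridge has locked C2 and C4 cis, resolving the C4 carbinol resolves C2 as well. Lipase-catalysed acylation (immobilised Candida antarctica lipase B, vinyl acetate, t-BuOMe, rt) should acetylate the primary hydroxyl of both antipodes but the benzylic hydroxyl only of the (4R)-antipode, which is the usual preference of this enzyme for aryl carbinols. This gives the diacetate 2-{(2S,4R)-4-acetoxy-6-[(tert-butyldimethylsilyl)oxy]-2-methylchroman-2-yl}ethyl acetate F1 and the monoacetate of the antipode, 2-{(2R,4S)-6-[(tert-butyldimethylsilyl)oxy]-4-hydroxy-2-methylchroman-2-yl}ethyl acetate F2. After chromatographic separation, F1 is cleaved with i-Bu2AlH (CH2Cl2, −78 °C) to return enantiopure 7.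

2. Step 4. The cis C4 hydroxyl may attack the activated primary carbon and close a bridged cyclic ether, or the benzylic hydroxyl may itself be activated and ionise. The fallback sets out from 7 and comes back at 9, bypassing 8. Primary-selective acylation (t-BuCOCl, pyridine, CH2Cl2, 0 °C) gives 2-{(2S,4R)-6-[(tert-butyldimethylsilyl)oxy]-4-hydroxy-2-methylchroman-2-yl}ethyl 2,2-dimethylpropanoate F3. Burgess dehydration gives the chromene ester 2-{(2S)-6-[(tert-butyldimethylsilyl)oxy]-2-methyl-2H-chromen-2-yl}ethyl 2,2-dimethylpropanoate F4. Cleavage with i-Bu2AlH (CH2Cl2, −78 °C) gives 2-{(2S)-6-[(tert-butyldimethylsilyl)oxy]-2-methyl-2H-chromen-2-yl}ethan-1-ol F5, which has no second hydroxyl and is iodinated (I2, PPh3, imidazole) to 9.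

3. Step 8. Zinc insertion may be sluggish, the alkylzinc may be protonated or homocoupled, the alkylpalladium intermediate may undergo β-hydride elimination, or zerovalent palladium may ionise the allylic aryl ether (C2–O1). The fallback reverses the polarity and avoids palladium; it sets out from 14 and 9 and comes back at 16. Iodine–lithium exchange on 14 (t-BuLi, Et2O, −78 °C) gives [(1E)-2-methyl-4-(2,6,6-trimethylcyclohex-1-en-1-yl)but-1-en-1-yl]lithium F6. MgBr2·OEt2 converts it into [(1E)-2-methyl-4-(2,6,6-trimethylcyclohex-1-en-1-yl)but-1-en-1-yl]magnesium bromide F7. Iron-catalysed alkylation of this alkenyl Grignard reagent with the primary iodide 9 (Fe(acac)3 5 mol %, TMEDA, hexamethylenetetramine, THF, 0 °C) should give 16 with retention of the E geometry.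

**Further compounds**
F1 | step 2 | 2-{(2S,4R)-4-acetoxy-6-[(tert-butyldimethylsilyl)oxy]-2-methylchroman-2-yl}ethyl acetate | C[C@]1(CCOC(C)=O)C[C@@H](OC(C)=O)c2cc(O[Si](C)(C)C(C)(C)C)ccc2O1
F2 | step 2 | 2-{(2R,4S)-6-[(tert-butyldimethylsilyl)oxy]-4-hydroxy-2-methylchroman-2-yl}ethyl acetate | C[C@@]1(CCOC(C)=O)C[C@H](O)c2cc(O[Si](C)(C)C(C)(C)C)ccc2O1
F3 | step 4 | 2-{(2S,4R)-6-[(tert-butyldimethylsilyl)oxy]-4-hydroxy-2-methylchroman-2-yl}ethyl 2,2-dimethylpropanoate | C[C@]1(CCOC(=O)C(C)(C)C)C[C@@H](O)c2cc(O[Si](C)(C)C(C)(C)C)ccc2O1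
F4 | step 4 | 2-{(2S)-6-[(tert-butyldimethylsilyl)oxy]-2-methyl-2H-chromen-2-yl}ethyl 2,2-dimethylpropanoate | C[C@]1(CCOC(=O)C(C)(C)C)C=Cc2cc(O[Si](C)(C)C(C)(C)C)ccc2O1
F5 | step 4 | 2-{(2S)-6-[(tert-butyldimethylsilyl)oxy]-2-methyl-2H-chromen-2-yl}ethan-1-ol | C[C@]1(CCO)C=Cc2cc(O[Si](C)(C)C(C)(C)C)ccc2O1
F6 | step 8 | [(1E)-2-methyl-4-(2,6,6-trimethylcyclohex-1-en-1-yl)but-1-en-1-yl]lithium | [Li]/C=C(\C)CCC1=C(C)CCCC1(C)C
F7 | step 8 | [(1E)-2-methyl-4-(2,6,6-trimethylcyclohex-1-en-1-yl)but-1-en-1-yl]magnesium bromide | Br[Mg]/C=C(\C)CCC1=C(C)CCCC1(C)C
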